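## Analysis of the target

The target 12 is an achiral acylresorcinol of the malabaricone type. A 2,6-dihydroxyphenyl ketone (ring B, carbonyl carbon C1) is joined through eight unbranched methylene groups (C2–C9) to a 4-hydroxy-3-methoxyphenyl group (ring A) at C9. It has no stereocentre and no ring that must be built, since both benzene rings occur in cheap commercial compounds. The sensitive groups are three phenols, one aryl methyl ether that must survive, and an aryl ketone that must not be reduced. The ring A phenol is electron-rich and easily oxidised, and the two ring B phenols are hydrogen-bonded to the carbonyl. The methyl ether forbids any late ether cleavage that cannot tell methyl from the protecting group. Ring B is awkward because the acyl group sits on the carbon between the two oxygens, where electrophilic acylation does not go, so this pattern is better bought than made. The real difficulty is the exact length of the chain: a homologue one CH2 shorter or longer would be almost impossible to separate. The strategy rests on three facts. Ring A with C9 and C8 is the carbon skeleton of eugenol 8 less its terminal CH2. C1 with ring B is the skeleton of 1. The chain C2–C9 is saturated and unbranched, so a C7=C8 double bond made by cross-metathesis can be erased by the hydrogenation that also removes benzyl ethers from ring B.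

## Retrosynthetic reasoning

**12 ⇒ 9.** The last operation is fixed first. A C7=C8 double bond is written into the chain and the two ring B hydroxyls are masked as benzyl ethers, which gives 9. One catalytic hydrogenation undoes both changes: the alkene is saturated (10) and the benzyl groups then leave one after the other (11, then 12). Benzyl is chosen because its removal leaves the ring A methyl ether untouched and needs no separate step. The forward reaction has to saturate and deprotect without reducing the C1 ketone.

**9 ⇒ 7 + 8.** The C7=C8 bond is cut by alkene cross-metathesis. The cut is placed here because C8, C9 and ring A are then exactly eugenol 8, used as bought and with its phenol free. No other position in the chain lets one whole fragment come from a catalogue. The cut lies five methylene groups from the carbonyl, so the ketone partner 7 behaves as an ordinary terminal alkene. The gain is convergence, with the ring A half costing no step. The forward reaction has to join two terminal alkenes in preference to their homodimers and without migration of either double bond, because migration would change the chain length.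

**7 ⇒ 4 + 5.** The C2–C3 bond is cut. Ketone 4 has a single enolisable position, its methyl group, which becomes C2. The six carbons of 5 become C3–C8 by alkylation of the enolate 6. The opposite choice, acylating ring B with an eight-carbon unit, is rejected: electrophilic substitution of a 1,3-dioxygenated benzene goes para to one oxygen and not between the two, whereas 1 already carries the carbonyl on the right carbon. The forward reaction has to stop at monoalkylation.

**4 ⇒ 1 + 2.** Two O–benzyl bonds are cut. Double benzylation of 1 with 2 passes through the mono-ether 3. It removes the acidic phenols before the enolate chemistry and installs the groups that the final hydrogenation takes off.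

## Alternatives that were turned down

Alternative 1: Ring B itself is taken apart by a cyclobutenone–alkyne benzannulation. Heating cyclobut-2-en-1-one (A2) with the ynol ether A3 should open A2 to its ketene form, which adds to the alkyne in a [2+2] step. A second four-electron ring opening and a six-electron electrocyclisation then close ring B and give the phenol A1. In its favour, the chain is placed between the two oxygens with complete regiocontrol, which classical aromatic substitution cannot do, and the step is convergent. Against it, this ring B pattern can simply be bought in 1. A2 is volatile, polymerises readily and is laborious to prepare. A3 needs the whole aryl-terminated chain to be built first and then converted into a sensitive ynol ether. A1 still carries C1 as a silyl-protected alcohol and one ring B oxygen as an ethyl ether. Desilylation, oxidation, de-ethylation in the presence of the ring A methyl ether and debenzylation must therefore follow, at least four steps where the chosen route needs one. On regiocontrol of ring B the two strategies are equal; on step economy and on handling of the key reagents the chosen route is clearly ahead.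

Alternative 2: The C1'–C6' bond of ring B is disconnected to the open-chain 3-silyloxy-5,7-dioxo ester A5. With NaOMe, the carbon between the two ketones should attack the ester in a Claisen cyclisation. The resulting cyclohexanedione should lose the silyloxy group and tautomerise to the aromatic ketone A4, which is one hydrogenolysis away from the target. In its favour, the sequence is biomimetic, aromatisation is a strong driving force, the ring B hydroxyls never need protection, and it does not depend on a statistical coupling. On those two points it is stronger than the chosen strategy. Against it, A5 is a fragile chain with four oxygen functions that would take many steps to assemble. Under base it has competing paths: premature β-elimination of the silyloxy group towards either carbonyl, O-acylation to a lactone, and retro-Claisen cleavage of the diketone. The ring A end of the chain must still be made separately. The chosen strategy offers instead four steps from catalogue compounds, with both rings bought intact.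

Alternative 3: The C2–C3 bond is formed by hydrogen-borrowing alkylation of ketone 4 with the alcohol 7-(4-benzyloxy-3-methoxyphenyl)heptan-1-ol (A6) under [Cp*IrCl2]2 and KOH, giving the fully benzylated ketone A7 with water as the only by-product. The iridium complex dehydrogenates A6 to the aldehyde, which condenses with the enolate of 4, and the enone is reduced by the iridium hydride. In its favour, the twisted carbonyl of 4, flanked by two ortho substituents, resists reduction and self-condensation, and condensation followed by reduction can only monoalkylate. On that point it is stronger than the enolate alkylation used in step 2 of the chosen route, which forms the same bond. Against it, A6 is not a catalogue compound. Attaching a seven-carbon hydroxyalkyl chain to ring A would cost several steps and a protecting group on the ring A phenol, and the coupling needs hot alkali. In exchange for a less selective C2–C3 alkylation, the chosen strategy takes the ring A half from eugenol 8 with no preparation and reaches the target in about half the number of steps.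

Key step: step 3

Remark: 9 is drawn as the E isomer; the cross-metathesis should also give some Z isomer, which is carried along because step 4 removes the double bond.

## Route

Step 1
Reactants: 1 2',6'-dihydroxyacetophenone; 2 benzyl bromide
Product: 4 1-[2,6-bis(benzyloxy)phenyl]ethan-1-one, via mono-benzyl ether 3 (not isolated)
Conditions: 2 (2.5 equiv), K2CO3 (4 equiv), DMF, 70 °C
Reagents that add atoms: none
Why: Williamson ether synthesis, an SN2 reaction of each phenoxide with benzyl bromide. The second hydroxyl is slowed by its hydrogen bond to the carbonyl, which warm DMF and excess carbonate should overcome.

Step 2
Reactants: 4 1-[2,6-bis(benzyloxy)phenyl]ethan-1-one; 5 6-bromohex-1-ene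
Product: 7 1-[2,6-bis(benzyloxy)phenyl]oct-7-en-1-one, via lithium enolate 6 (not isolated)
Conditions: LiN(iPr)2 (1.05 equiv), THF, −78 °C; then 5 (1.2 equiv), DMPU, −78 °C to rt
Reagents that add atoms: none
Why: Kinetic deprotonation of the only enolisable position, then SN2 alkylation of the lithium enolate by the primary bromide, accelerated by DMPU. The two ortho benzyloxy groups shield the carbonyl against self-aldol addition, and the near-stoichiometric base and low temperature should limit proton exchange and hence dialkylation.

Step 3
Reactants: 7 1-[2,6-bis(benzyloxy)phenyl]oct-7-en-1-one; 8 eugenol (4-allyl-2-methoxyphenol)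
Product: 9 (E)-1-[2,6-bis(benzyloxy)phenyl]-9-(4-hydroxy-3-methoxyphenyl)non-7-en-1-one
Conditions: 8 (3 equiv), second-generation Grubbs catalyst RuCl2(H2IMes)(PCy3)(=CHPh) (5 mol%), 1,4-benzoquinone (10 mol%), CH2Cl2, 40 °C, argon sparge
Reagents that add atoms: none
Why: Alkene cross-metathesis by the metallacyclobutane mechanism: loss of PCy3 from the divalent ruthenium benzylidene gives the 14-electron carbene, which adds a terminal alkene in a [2+2] step to a ruthenacyclobutane and cycloreverts to a new alkylidene; alternating engagement of 7 and 8 joins C7 of 7 to C8 of 8 and expels the two terminal CH2 groups as ethene, whose escape from the refluxing solution drives the equilibria forward. The closest known reaction type is the ruthenium-catalysed cross-metathesis of allylbenzenes, eugenol among them, with unhindered terminal alkenes. No ring is closed and no stereocentre is created; the only new stereochemical element is the geometry of C7=C8, which secondary metathesis should bias towards E and which is irrelevant because step 4 saturates the bond. The selectivity needed is cross-coupling over self-coupling: both partners are unhindered monosubstituted alkenes of similar reactivity, so the outcome is statistical, and a threefold excess of the cheap partner 8 should channel the limiting ketone 7 into 9, while any homodimer of 7 stays metathesis-active and is drawn into 9 by further exchange with 8. The second requirement is that neither terminal double bond migrates before it reacts, since a migrated alkene would give a chain one carbon short; 1,4-benzoquinone intercepts the ruthenium hydrides responsible and the mild temperature limits their formation. In the substrates, the free phenol of 8 is tolerated by the ruthenium carbene, the ketone of 7 is shielded by two ortho benzyloxy groups and separated from the alkene by five methylene groups so that it cannot form a small chelate with ruthenium, and the benzyl ethers are inert. The three possible coupling products carry none, one or two free phenols, so 9 should separate easily from both homodimers by chromatography.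

Step 4
Reactants: 9 (E)-1-[2,6-bis(benzyloxy)phenyl]-9-(4-hydroxy-3-methoxyphenyl)non-7-en-1-one
Product: 12 1-(2,6-dihydroxyphenyl)-9-(4-hydroxy-3-methoxyphenyl)nonan-1-one, via saturated dibenzyl ether 10 (not isolated), via saturated monobenzyl ether 11 (not isolated)
Conditions: H2 (1 atm), 10% Pd/C, EtOAc–EtOH, rt
Reagents that add atoms: none
Why: Heterogeneous catalytic hydrogenation saturates the disubstituted alkene, and hydrogenolysis on the same catalyst cleaves the two aryl benzyl ethers to toluene. The ketone should survive because it is flanked by two ortho substituents and, once a phenol is freed, held in a hydrogen-bonded form that resists reduction; the methyl ether and both arenes are inert at 1 atm and rt.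

## Compound list

1 | 2',6'-dihydroxyacetophenone | CC(=O)c1c(O)cccc1O | starting material
2 | benzyl bromide | BrCc1ccccc1 | starting material
3 | 1-[2-(benzyloxy)-6-hydroxyphenyl]ethan-1-one | CC(=O)c1c(O)cccc1OCc1ccccc1 | intermediate (not isolated)
4 | 1-[2,6-bis(benzyloxy)phenyl]ethan-1-one | CC(=O)c1c(OCc2ccccc2)cccc1OCc1ccccc1 | intermediate
5 | 6-bromohex-1-ene | BrCCCCC=C | starting material
6 | lithium 1-[2,6-bis(benzyloxy)phenyl]ethen-1-olate | [Li]OC(=C)c1c(OCc2ccccc2)cccc1OCc1ccccc1 | intermediate (not isolated)
7 | 1-[2,6-bis(benzyloxy)phenyl]oct-7-en-1-one | C=CCCCCCC(=O)c1c(OCc2ccccc2)cccc1OCc1ccccc1 | intermediate
8 | eugenol (4-allyl-2-methoxyphenol) | C=CCc1ccc(O)c(OC)c1 | starting material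
9 | (E)-1-[2,6-bis(benzyloxy)phenyl]-9-(4-hydroxy-3-methoxyphenyl)non-7-en-1-one | COc1cc(C/C=C/CCCCCC(=O)c2c(OCc3ccccc3)cccc2OCc2ccccc2)ccc1O | intermediate
10 | 1-[2,6-bis(benzyloxy)phenyl]-9-(4-hydroxy-3-methoxyphenyl)nonan-1-one | COc1cc(CCCCCCCCC(=O)c2c(OCc3ccccc3)cccc2OCc2ccccc2)ccc1O | intermediate (not isolated)
11 | 1-[2-(benzyloxy)-6-hydroxyphenyl]-9-(4-hydroxy-3-methoxyphenyl)nonan-1-one | COc1cc(CCCCCCCCC(=O)c2c(O)cccc2OCc2ccccc2)ccc1O | intermediate (not isolated)
12 | 1-(2,6-dihydroxyphenyl)-9-(4-hydroxy-3-methoxyphenyl)nonan-1-one | COc1cc(CCCCCCCCC(=O)c2c(O)cccc2O)ccc1O | target

## Step count and least certain steps

Total step count: 4. Longest linear sequence: 4 steps (1 → 4 → 7 → 9 → 12); eugenol 8 enters without preparation.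

**Step 3 (key step).** The most likely failure is loss of chain-length fidelity. Ruthenium hydrides formed as the catalyst decomposes can move the terminal double bond of 8 into conjugation with ring A, or that of 7 along the chain. Metathesis of a migrated alkene then gives a product one carbon short, which after step 4 would be almost inseparable from 12. A second, milder problem is self-metathesis of each partner, which lowers the amount of 7 that ends up in 9.

The fallback avoids metathesis and fixes the chain length by the reagents. It sets out from 4 and comes back to the route at 10. Enolate 6 is generated as in step 2 and alkylated with commercial 7-bromohept-1-ene (BrCCCCCC=C) to give 1-[2,6-bis(benzyloxy)phenyl]non-8-en-1-one F1. Hydroboration of the terminal alkene with 9-BBN (THF, rt; the shielded ketone reacts far more slowly) gives 1-[2,6-bis(benzyloxy)phenyl]-9-(9-borabicyclo[3.3.1]nonan-9-yl)nonan-1-one F2. F2 is coupled without isolation with commercial 4-bromo-2-methoxyphenol (COc1cc(Br)ccc1O) in a B-alkyl Suzuki–Miyaura reaction (Pd(OAc)2, SPhos, aqueous K3PO4, THF, 65 °C), which forms the C9–ring A bond and gives 10. Compound 10 is then hydrogenolysed under the conditions of step 4 to 12.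

**Step 2.** The most likely failure is over-alkylation. Proton exchange between enolate 6 and product 7 during the slow reaction with an unactivated primary bromide would lead to dialkylation at C2, together with unreacted 4; some O-alkylation is also conceivable in the presence of DMPU.

The fallback replaces the ketone enolate by a stabilised β-keto ester enolate, which monoalkylates cleanly. It sets out from 4 and comes back to the route at 7. Claisen condensation of 4 with diethyl carbonate (NaH, toluene, reflux) gives ethyl 3-[2,6-bis(benzyloxy)phenyl]-3-oxopropanoate F3. Alkylation with 5 (K2CO3, NaI cat., DMF, 60 °C) gives ethyl 2-[2,6-bis(benzyloxy)benzoyl]oct-7-enoate F4. Saponification and decarboxylation (KOH, aqueous EtOH, then aqueous HCl, warm) give 7.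

**Step 4.** The most likely failure is reduction of the C1 carbonyl to the benzylic alcohol and further to a methylene group. This could compete if the second benzyl ether, which is hindered and ortho to the carbonyl, cleaves slowly and the reaction is prolonged. Incomplete debenzylation is the opposite risk.

The fallback separates the two events and removes the benzyl groups without hydrogen. It sets out from 9 and comes back to the route at 12. Alkene-only hydrogenation over a sulfide-poisoned catalyst (H2, Pd/C, Ph2S, EtOAc, rt) gives 10, which is isolated. Debenzylation with BCl3 and pentamethylbenzene as cation scavenger (CH2Cl2, −78 °C) then gives 12, under conditions in which neither the ketone nor the ring A methyl ether should react. This fallback makes no compound outside the compound list.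

## Further compounds

F1 | step 3 | 1-[2,6-bis(benzyloxy)phenyl]non-8-en-1-one | C=CCCCCCCC(=O)c1c(OCc2ccccc2)cccc1OCc1ccccc1
F2 | step 3 | 1-[2,6-bis(benzyloxy)phenyl]-9-(9-borabicyclo[3.3.1]nonan-9-yl)nonan-1-one | O=C(CCCCCCCCB1C2CCCC1CCC2)c1c(OCc2ccccc2)cccc1OCc1ccccc1
F3 | step 2 | ethyl 3-[2,6-bis(benzyloxy)phenyl]-3-oxopropanoate | CCOC(=O)CC(=O)c1c(OCc2ccccc2)cccc1OCc1ccccc1
F4 | step 2 | ethyl 2-[2,6-bis(benzyloxy)benzoyl]oct-7-enoate (racemic) | CCOC(=O)C(CCCCC=C)C(=O)c1c(OCc2ccccc2)cccc1OCc1ccccc1
F0 | step 4 | none | none
A1 | alternative 1 | 2-[9-(4-benzyloxy-3-methoxyphenyl)-1-(tert-butyldimethylsilyloxy)nonyl]-3-ethoxyphenol (racemic) | CCOc1cccc(O)c1C(O[Si](C)(C)C(C)(C)C)CCCCCCCCc1ccc(OCc2ccccc2)c(OC)c1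
A2 | alternative 1 | cyclobut-2-en-1-one | O=C1C=CC1
A3 | alternative 1 | tert-butyl{[11-(4-benzyloxy-3-methoxyphenyl)-1-ethoxyundec-1-yn-3-yl]oxy}dimethylsilane (racemic) | CCOC#CC(O[Si](C)(C)C(C)(C)C)CCCCCCCCc1ccc(OCc2ccccc2)c(OC)c1
A4 | alternative 2 | 9-(4-benzyloxy-3-methoxyphenyl)-1-(2,6-dihydroxyphenyl)nonan-1-one | COc1cc(CCCCCCCCC(=O)c2c(O)cccc2O)ccc1OCc1ccccc1
A5 | alternative 2 | methyl 15-(4-benzyloxy-3-methoxyphenyl)-3-(tert-butyldimethylsilyloxy)-5,7-dioxopentadecanoate (racemic) | COC(=O)CC(O[Si](C)(C)C(C)(C)C)CC(=O)CC(=O)CCCCCCCCc1ccc(OCc2ccccc2)c(OC)c1
A6 | alternative 3 | 7-(4-benzyloxy-3-methoxyphenyl)heptan-1-ol | OCCCCCCCc1ccc(OCc2ccccc2)c(OC)c1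
A7 | alternative 3 | 1-[2,6-bis(benzyloxy)phenyl]-9-(4-benzyloxy-3-methoxyphenyl)nonan-1-one | O=C(CCCCCCCCc1ccc(OCc2ccccc2)c(OC)c1)c1c(OCc2ccccc2)cccc1OCc1ccccc1
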